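**Plan** (labdane numbering)

- Retrosynthesis: both acetates come off last and the C7=C8–C17 allylic acetate of ring B is read as a reduced enal. Ring B is then cut at C7–C8 (aldol condensation) and at C9–C10 (addition of a tertiary C10 radical to an enal). This is possible because C8 carries the C17 carbonyl and because quaternary C10 bears a methyl (C20) that can be the CH2 of an exocyclic C10=C20 alkene.
- The cuts leave a ring A aldehyde (C1–C7, C10, C18–C20) and an acyclic (E)-enal (C8, C9, C11–C17) that already holds the C11–C15 chain.
- Forward, ring A: 3-methylcyclohexenone, cuprate addition with enol carbonate trapping, palladium-catalysed decarboxylative allylation, ozonolysis, acetal, methylenation, hydrolysis. Enal: (S)-citronellol, acetylation, ozonolysis, Wittig.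
- Ring B is formed and the chain joined in one operation by an iron-hydride radical–polar crossover annulation with dehydration; Luche reduction and acetylation finish.
- Stereochemistry: C13 from (S)-citronellol; C5 from the chiral palladium catalyst; C10 and C9 in the annulation, under control of C5 and the axial C4 methyl.

Key step: step 10

Assumption: the (R,R) antipode of the ANDEN-phenyl diphosphine ligand, N,N'-(9,10-dihydro-9,10-ethanoanthracene-11,12-diyl)bis(2-diphenylphosphinobenzamide), is taken to deliver (S)-4; if the sense of induction on this enolate is the opposite, the (S,S) ligand is used and nothing else changes.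

**Route**

Step 1
Reactants: 1 3-methylcyclohex-2-en-1-one; 2 allyl chloroformate
Product: 3 allyl 3,3-dimethylcyclohex-1-en-1-yl carbonate
Conditions: Me2CuLi (from MeLi and CuI), Et2O, 0 °C; then 2, TMEDA, THF, −78 °C → rt
Reagents that add atoms: lithium dimethylcuprate, [Li+].C[Cu-]C; allyl chloroformate (2), C=CCOC(Cl)=O
Why: Conjugate addition of the Gilman cuprate gives the regiodefined lithium enolate next to the new gem-dimethyl carbon, and O-acylation of this hindered enolate by the chloroformate in the presence of TMEDA (enolate trapping) gives the enol carbonate; no stereocentre is formed.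

Step 2
Reactants: 3 allyl 3,3-dimethylcyclohex-1-en-1-yl carbonate
Product: 4 (S)-2-allyl-3,3-dimethylcyclohexan-1-one
Conditions: Pd2(dba)3·CHCl3 (2.5 mol %), (R,R)-ANDEN-phenyl diphosphine ligand (5.5 mol %), 1,4-dioxane, rt
Reagents that add atoms: none
Why: Decarboxylative asymmetric allylic alkylation (Tsuji–Trost type): zerovalent palladium ionises the allyl carbonate, CO2 is lost, and the enolate/π-allylpalladium pair recombines at C2 inside the chiral pocket under neutral conditions, so the tertiary α-centre (C5 of the target) is set by the catalyst and is not equilibrated afterwards.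

Step 3
Reactants: 4 (S)-2-allyl-3,3-dimethylcyclohexan-1-one
Product: 5 (S)-2-(2,2-dimethyl-6-oxocyclohexyl)acetaldehyde
Conditions: O3, CH2Cl2, −78 °C; then PPh3, −78 °C → rt
Reagents that add atoms: ozone, [O-][O+]=O
Why: Ozonolysis with reductive work-up cleaves the only alkene to the aldehyde under cold, neutral conditions that leave the ketone and its α-stereocentre untouched.

Step 4
Reactants: 5 (S)-2-(2,2-dimethyl-6-oxocyclohexyl)acetaldehyde
Product: 6 (S)-2-(2,2-dimethoxyethyl)-3,3-dimethylcyclohexan-1-one
Conditions: HC(OMe)3, MeOH, PPTS (cat.), rt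
Reagents that add atoms: trimethyl orthoformate, COC(OC)OC
Why: Acid-catalysed acetalisation with an orthoformate is much faster at the unhindered aldehyde than at the α-branched ketone, so only the aldehyde is masked, and the weak acid is not expected to enolise the ketone toward C5.

Step 5
Reactants: 6 (S)-2-(2,2-dimethoxyethyl)-3,3-dimethylcyclohexan-1-one
Product: 7 (S)-2-(2,2-dimethoxyethyl)-1,1-dimethyl-3-methylidenecyclohexane
Conditions: Zn, CH2Br2, TiCl4, THF/CH2Cl2, 0 °C → rt (reagent pre-formed)
Reagents that add atoms: dibromomethane, BrCBr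
Why: Takai–Lombardo methylenation uses a non-basic zinc–titanium carbenoid that olefinates hindered, enolisable ketones without epimerising the adjacent stereocentre and normally tolerates acetals.

Step 6
Reactants: 7 (S)-2-(2,2-dimethoxyethyl)-1,1-dimethyl-3-methylidenecyclohexane
Product: 8 (S)-2-(2,2-dimethyl-6-methylidenecyclohexyl)acetaldehyde
Conditions: oxalic acid, THF/H2O, rt
Reagents that add atoms: water, O
Why: Mild aqueous acid hydrolysis of the dimethyl acetal frees the aldehyde without moving the exocyclic alkene or touching C5, which is no longer α to a carbonyl.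

Step 7
Reactants: 9 (S)-citronellol
Product: 10 (S)-3,7-dimethyloct-6-en-1-yl acetate
Conditions: Ac2O, pyridine, DMAP (cat.), CH2Cl2, 0 °C → rt
Reagents that add atoms: acetic anhydride, CC(=O)OC(C)=O
Why: DMAP-catalysed acetylation of the primary alcohol installs the C15 acetate of the target at the outset; the C13 stereocentre is remote and unaffected.

Step 8
Reactants: 10 (S)-3,7-dimethyloct-6-en-1-yl acetate
Product: 11 (S)-3-methyl-6-oxohexyl acetate
Conditions: O3, CH2Cl2, −78 °C; then PPh3, −78 °C → rt
Reagents that add atoms: ozone, [O-][O+]=O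
Why: Ozonolysis of the trisubstituted alkene with reductive work-up gives the aldehyde, the acetate being inert.

Step 9
Reactants: 11 (S)-3-methyl-6-oxohexyl acetate; 12 (triphenylphosphoranylidene)acetaldehyde
Product: 13 (3S,6E)-3-methyl-8-oxooct-6-en-1-yl acetate
Conditions: PhMe, 80 °C
Reagents that add atoms: (triphenylphosphoranylidene)acetaldehyde (12), O=CC=P(c1ccccc1)(c1ccccc1)c1ccccc1
Why: Wittig olefination with the stabilised formylmethylene ylide gives the (E)-enal, and a small excess of ylide at moderate temperature limits a second homologation of the product.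

Step 10
Reactants: 8 (S)-2-(2,2-dimethyl-6-methylidenecyclohexyl)acetaldehyde; 13 (3S,6E)-3-methyl-8-oxooct-6-en-1-yl acetate
Product: 15 (5S,9R,10S,13S)-17-oxolabd-7-en-15-yl acetate, via aldol (13S)-7-hydroxy-17-oxolabdan-15-yl acetate 14 (not isolated)
Conditions: Fe(acac)3 (0.3 equiv), PhSiH3 (2.5 equiv), 13 (2 equiv), EtOH/(CH2OH)2 (5:1), 0 °C → rt; then solvent exchange, p-TsOH·H2O (cat.), PhMe, 50 °C
Reagents that add atoms: none
Why: Fe(acac)3 and PhSiH3 form an iron hydride that transfers a hydrogen atom to C20 of the electron-rich 1,1-disubstituted alkene of 8; the tertiary C10 radical adds to the β-carbon (C9) of enal 13 (Giese addition, C9–C10), the α-formyl radical is reduced by divalent iron to an iron enolate, and this attacks the C7 aldehyde through C8 (aldol, C7–C8) to give 14, from which the acid treatment eliminates water to leave the C7=C8–C17 enal. The closest known reaction type is the iron-hydride radical–polar crossover annulation of γ,δ-unsaturated aldehydes with α,β-unsaturated carbonyl acceptors, followed here by an ordinary aldol dehydration. Ring B closes in the aldol event in a 6-(enolexo)-exo-trig mode, the preceding C9–C10 bond formation being intermolecular. C10 is controlled by ring A: the axial C4 methyl blocks axial attack on the radical, so the new C9–C10 bond forms equatorially, C20 becomes axial and, with the C6 arm equatorial on C5, the decalin is trans-fused. C9 is set by the enal face that meets the radical: the C9 hydrogen is expected to sit next to the C6 arm and the rigid formyl-vinyl unit to point away from ring A, which after rotation and closure leaves the C11 chain equatorial on ring B (9R), and this acyclic facial choice is the least certain element of the step. The step needs cross-selectivity between the two alkenes and this follows from their polarity, since only the unactivated alkene takes up the hydrogen atom and only the enal accepts the nucleophilic tertiary radical, while the acetate and the aldehydes are inert to the hydride.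

Step 11
Reactants: 15 (5S,9R,10S,13S)-17-oxolabd-7-en-15-yl acetate
Product: 16 (5S,9R,10S,13S)-17-hydroxylabd-7-en-15-yl acetate
Conditions: NaBH4, CeCl3·7H2O, MeOH, 0 °C
Reagents that add atoms: none
Why: Luche reduction delivers hydride 1,2 to the enal and gives the allylic alcohol at 0 °C without touching the trisubstituted alkene or, in the short reaction time, the acetate.

Step 12
Reactants: 16 (5S,9R,10S,13S)-17-hydroxylabd-7-en-15-yl acetate
Product: 17 (5S,9R,10S,13S)-labd-7-ene-15,17-diyl diacetate
Conditions: Ac2O, pyridine, DMAP (cat.), CH2Cl2, rt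
Reagents that add atoms: acetic anhydride, CC(=O)OC(C)=O
Why: Acetylation of the primary allylic alcohol completes the diacetate, and any C15 acetate lost in the preceding steps would be restored by the same reagent.

**Compound list**

1 | 3-methylcyclohex-2-en-1-one | CC1=CC(=O)CCC1 | starting material
2 | allyl chloroformate | C=CCOC(Cl)=O | starting material
3 | allyl 3,3-dimethylcyclohex-1-en-1-yl carbonate | C=CCOC(=O)OC1=CC(C)(C)CCC1 | intermediate
4 | (S)-2-allyl-3,3-dimethylcyclohexan-1-one | O=C1CCCC(C)(C)[C@@H]1CC=C | intermediate
5 | (S)-2-(2,2-dimethyl-6-oxocyclohexyl)acetaldehyde | O=C1CCCC(C)(C)[C@@H]1CC=O | intermediate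
6 | (S)-2-(2,2-dimethoxyethyl)-3,3-dimethylcyclohexan-1-one | O=C1CCCC(C)(C)[C@@H]1CC(OC)OC | intermediate
7 | (S)-2-(2,2-dimethoxyethyl)-1,1-dimethyl-3-methylidenecyclohexane | C=C1CCCC(C)(C)[C@@H]1CC(OC)OC | intermediate
8 | (S)-2-(2,2-dimethyl-6-methylidenecyclohexyl)acetaldehyde | C=C1CCCC(C)(C)[C@@H]1CC=O | intermediate
9 | (S)-citronellol | OCC[C@@H](C)CCC=C(C)C | starting material
10 | (S)-3,7-dimethyloct-6-en-1-yl acetate | CC(=O)OCC[C@@H](C)CCC=C(C)C | intermediate
11 | (S)-3-methyl-6-oxohexyl acetate | CC(=O)OCC[C@@H](C)CCC=O | intermediate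
12 | (triphenylphosphoranylidene)acetaldehyde | O=CC=P(c1ccccc1)(c1ccccc1)c1ccccc1 | starting material
13 | (3S,6E)-3-methyl-8-oxooct-6-en-1-yl acetate | O=C/C=C/CC[C@H](C)CCOC(C)=O | intermediate
14 | (13S)-7-hydroxy-17-oxolabdan-15-yl acetate (C7 and C8 unassigned, both erased on dehydration) | CC(=O)OCC[C@@H](C)CC[C@H]1C(C=O)C(O)C[C@H]2C(C)(C)CCC[C@]12C | intermediate
15 | (5S,9R,10S,13S)-17-oxolabd-7-en-15-yl acetate | CC(=O)OCC[C@@H](C)CC[C@H]1C(C=O)=CC[C@H]2C(C)(C)CCC[C@]12C | intermediate
16 | (5S,9R,10S,13S)-17-hydroxylabd-7-en-15-yl acetate | CC(=O)OCC[C@@H](C)CC[C@H]1C(CO)=CC[C@H]2C(C)(C)CCC[C@]12C | intermediate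
17 | (5S,9R,10S,13S)-labd-7-ene-15,17-diyl diacetate | CC(=O)OCC[C@@H](C)CC[C@H]1C(COC(C)=O)=CC[C@H]2C(C)(C)CCC[C@]12C | target

**Count**

Total steps: 12. Longest linear sequence: 9 (steps 1–6, 10, 11, 12).

**Steps most likely to fail**

1. Step 10.
- What may go wrong: the hindered tertiary radical may be quenched by a second hydrogen atom, or the enal consumed by oligomerisation, faster than the radical adds to the β-substituted acceptor. The enal may also be attacked with little facial preference, so that C9 forms as a mixture of epimers.
- Fallback (sets out from 8 and 11, comes back at 17): the C9–C10 bond is closed inside the ring instead of between two molecules.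
- Aldehyde 8 is homologated with methyl diazoacetate and SnCl2 (Roskamp reaction) to the β-keto ester methyl 4-[(1S)-2,2-dimethyl-6-methylidenecyclohexyl]-3-oxobutanoate F1.
- Knoevenagel condensation of F1 with aldehyde 11 (piperidine, AcOH) gives the alkylidene β-keto ester methyl (6S)-8-acetoxy-2-{[(1S)-2,2-dimethyl-6-methylidenecyclohexyl]acetyl}-6-methyloct-2-enoate F2.
- Under Fe(acac)3/PhSiH3 in EtOH the C10 radical now adds to C9 of the doubly activated alkene in a 6-endo-trig closure. For the isomer of F2 with the chain cis to the ester, the chair transition state places the C11 chain equatorial on ring B; the alkene isomers of F2 interconvert under amine catalysis, so the other one can be recycled. The product is the bicyclic β-keto ester methyl (13S)-15-acetoxy-7-oxolabdan-17-oate F3.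
- NaBH4 in MeOH reduces the C7 ketone to methyl (13S)-15-acetoxy-7-hydroxylabdan-17-oate F4, and p-TsOH in warm toluene dehydrates it to the conjugated ester methyl (13S)-15-acetoxylabd-7-en-17-oate F5.
- i-Bu2AlH reduces both esters to (13S)-labd-7-ene-15,17-diol F6, and acetylation under the conditions of step 12 gives 17.

2. Step 2.
- What may go wrong: proton transfer between the palladium enolate and the product, or slow recombination at the carbon flanked by the quaternary centre, may erode the enantiomeric purity or lead to regioisomeric and doubly allylated ketone.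
- Fallback (sets out from 1, comes back at 4): the stereocentre is obtained by enzymatic resolution instead of asymmetric catalysis.
- Enone 1 is treated with Me2CuLi and the enolate is trapped with allyl bromide to give racemic 2-allyl-3,3-dimethylcyclohexan-1-one F7.
- LiBH(s-Bu)3 reduces F7 from the equatorial side to racemic cis-2-allyl-3,3-dimethylcyclohexan-1-ol F8.
- Acylation with vinyl acetate and Candida antarctica lipase B is expected, from the usual preference of lipases for secondary alcohols, to convert the (1R) enantiomer into (1R,2S)-2-allyl-3,3-dimethylcyclohexyl acetate F9, which is separated from the unreacted enantiomeric alcohol.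
- K2CO3 in MeOH gives (1R,2S)-2-allyl-3,3-dimethylcyclohexan-1-ol F10, and oxidation with Dess–Martin periodinane, which does not enolise the product, returns 4.

3. Step 5.
- What may go wrong: slow addition of the carbenoid to the hindered carbonyl may let enolisation compete, with loss of configuration at C5, and the Lewis-acidic medium may cleave the acetal.
- Fallback (sets out from 6, comes back at 15): the carbonyl olefination is avoided altogether.
- Ketone 6 is deprotonated on its CH2 side with LiN(i-Pr)2 at −78 °C, which leaves C5 untouched, and the enolate is trapped with PhNTf2 to give (S)-6-(2,2-dimethoxyethyl)-5,5-dimethylcyclohex-1-en-1-yl trifluoromethanesulfonate F11.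
- Coupling with Me2CuLi gives (S)-6-(2,2-dimethoxyethyl)-1,5,5-trimethylcyclohex-1-ene F12.
- Hydrolysis as in step 6 gives (S)-2-(2,6,6-trimethylcyclohex-2-en-1-yl)acetaldehyde F13.
- The trisubstituted alkene of F13 takes up the hydrogen atom at C1 and so gives the same tertiary C10 radical; used in place of 8 under the conditions of step 10 it leads through 14 to 15.

Further compounds
F1 | step 10 | methyl 4-[(1S)-2,2-dimethyl-6-methylidenecyclohexyl]-3-oxobutanoate | C=C1CCCC(C)(C)[C@@H]1CC(=O)CC(=O)OC
F2 | step 10 | methyl (6S)-8-acetoxy-2-{[(1S)-2,2-dimethyl-6-methylidenecyclohexyl]acetyl}-6-methyloct-2-enoate (alkene isomers) | C=C1CCCC(C)(C)[C@@H]1CC(=O)C(C(=O)OC)=CCC[C@H](C)CCOC(C)=O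
F3 | step 10 | methyl (13S)-15-acetoxy-7-oxolabdan-17-oate (C8 enolisable) | CC(=O)OCC[C@@H](C)CC[C@H]1C(C(=O)OC)C(=O)C[C@H]2C(C)(C)CCC[C@]12C
F4 | step 10 | methyl (13S)-15-acetoxy-7-hydroxylabdan-17-oate (C7 and C8 unassigned) | CC(=O)OCC[C@@H](C)CC[C@H]1C(C(=O)OC)C(O)C[C@H]2C(C)(C)CCC[C@]12C
F5 | step 10 | methyl (13S)-15-acetoxylabd-7-en-17-oate | CC(=O)OCC[C@@H](C)CC[C@H]1C(C(=O)OC)=CC[C@H]2C(C)(C)CCC[C@]12C
F6 | step 10 | (13S)-labd-7-ene-15,17-diol | OCC[C@@H](C)CC[C@H]1C(CO)=CC[C@H]2C(C)(C)CCC[C@]12C
F7 | step 2 | racemic 2-allyl-3,3-dimethylcyclohexan-1-one | C=CCC1C(=O)CCCC1(C)C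
F8 | step 2 | racemic cis-2-allyl-3,3-dimethylcyclohexan-1-ol (relative configuration shown) | O[C@@H]1CCCC(C)(C)[C@@H]1CC=C
F9 | step 2 | (1R,2S)-2-allyl-3,3-dimethylcyclohexyl acetate | CC(=O)O[C@@H]1CCCC(C)(C)[C@@H]1CC=C
F10 | step 2 | (1R,2S)-2-allyl-3,3-dimethylcyclohexan-1-ol (single enantiomer) | O[C@@H]1CCCC(C)(C)[C@@H]1CC=C
F11 | step 5 | (S)-6-(2,2-dimethoxyethyl)-5,5-dimethylcyclohex-1-en-1-yl trifluoromethanesulfonate | O=S(=O)(OC1=CCCC(C)(C)[C@@H]1CC(OC)OC)C(F)(F)F
F12 | step 5 | (S)-6-(2,2-dimethoxyethyl)-1,5,5-trimethylcyclohex-1-ene | CC1=CCCC(C)(C)[C@@H]1CC(OC)OC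
F13 | step 5 | (S)-2-(2,6,6-trimethylcyclohex-2-en-1-yl)acetaldehyde | CC1=CCCC(C)(C)[C@@H]1CC=O
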